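The numbers in the tables are simulated for an exercise; scatter was added.

Neither earlier run can have levelled off by running out of substrate: the south-east run still held 62.0 % of it at 8.00 min, and the south run 74.0 % at 10.0 min. The south-east run is the flask asked about, followed so far.

the same everywhere: free catalyst 0.40 mM
- south-east: substrate 20 mM; reagent 21 mM; the very flask that is asked about, followed so far
- south: substrate 30 mM; reagent 21 mM; run made earlier
- flask: substrate 20 mM; reagent 21.0 mM

- south-east (time / min: target / %, substrate / %): 0.417: 6.3, 94.7; 1.00: 10.4, 87.9; 2.00: 18.6, 79.9; 3.00: 25.2, 74.7; 5.00: 31.7, 67.6; 6.00: 34.3, 64.8; 8.00: 37.4, 62.0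
- south (time / min: target / %, substrate / %): 1.33: 9.9, 90.5; 3.00: 16.5, 82.7; 4.00: 19.8, 80.0; 6.00: 22.8, 76.5; 8.00: 25.8, 75.2; 10.0: 26.2, 74.0

(scatter of a reading: 0.5 percentage points)

1. apparent order in reagent when 30 % of the substrate are converted (percent change of the rate of making target for one percent more reagent charged)
2. apparent order in free catalyst when 30 % of the substrate are converted (percent change of the rate of making target for one percent more free catalyst charged)

- no earlier run changes the charge of free catalyst; that part of a forecast is a guess
- no earlier run changes the charge of reagent; that part of a forecast is a guess

Minutes. The forecast was read first: an order of 1.3 in reagent (range 0.3 to 3.8) and 3.5 in free catalyst (range 1.5 to 4.6). Its author argued that both runs flatten near the same absolute target, which “points to catalyst death”, and called the reagent part a guess.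

The minute-taker objected on his own account. Reagent was never read, so its balance is open. Taking one reagent per target, as the forecast also did, he defined the reagent yield, the target made per reagent charged, and read it from the south run: 7.86 mM of target from 21 mM of reagent gives 37.4 %. He argued that the rest of the reagent had gone down a side path, not that the catalyst had died. Carried to the south-east flask, that reading gives an estimated plateau of 39.3 % of the substrate charged. The conversion asked about, 30 %, lies below it, so he committed to a rate there that hangs steeply on whatever shifts the yield, with a catalyst order above one. The two parted on why the target stops.

The flask gives 1.4 in reagent and 2.6 in free catalyst, so the forecast stands close on reagent and above on catalyst.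

    reagent + free catalyst → catalyst intermediate A (k = 11.1 M⁻¹ s⁻¹)
    catalyst intermediate A ⇌ catalyst intermediate B (K = 0.826, k = 0.315 s⁻¹)
    substrate + catalyst intermediate B ⇌ catalyst intermediate C (K = 110 M⁻¹, k = 156 M⁻¹ s⁻¹)
    catalyst intermediate C → free catalyst + target (k = 18.3 s⁻¹)
    2 reagent → self-condensation product (k = 0.301 M⁻¹ s⁻¹)

At 25.0 min the flask holds target 41.9 % of the substrate charged, against the estimate of 39.3 %, with free catalyst >99.9 % and reagent 0.0420 %, each of its own charge: reagent is the limiting reagent, though charged above substrate. The reagent yield of this flask is 39.9 %, and nearly all the rest, 12.6 mM of reagent, sits in 6.30 mM of self-condensation product, two reagent each. With that side step taken out of this flask, the order in free catalyst falls from 2.6 to 1.0.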